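The 14-membered carbocycle (cembrane numbering) is opened at C8–C9. This is the alkenyl–homoallyl bond of the 1,5-diene C7=C8–C9–C10–C11=C12, and it lies diametrically opposite the C1–C2 edge shared with the cis-fused α-methylene-γ-butyrolactone. The final step is an intramolecular Negishi coupling. It joins a C9 alkylzinc to a geometrically pure C8 alkenyl iodide that already carries the C19 acetoxymethyl group. One operation closes the macrocycle, transfers the C7=C8 geometry by retention and gives the target with no later adjustment. Because closure is remote, C1 and C2 are set earlier in an open-chain, catalyst-controlled syn-allylboration/lactonisation uniting two achiral halves. The precursor is seco-diiodide 26.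

Key step: step 17

Remark on numbering: C1 is the ring-fusion CH bearing C15. C2 is the ring-fusion CH bearing the lactone oxygen. The ring then runs C3=C4(CH3), C5, C6, C7=C8(C19H2OAc), C9, C10, C11=C12(CH3), C13, C14. C15 is the lactone α-carbon, C16 the lactone C=O and C17 the exocyclic CH2.

Remark on an assumption: the sense of induction of (R)-TRIP (attack on the Re face of the aldehyde) is carried over from simple allyl- and crotylboronates. If it proves opposite for boronate 10, the (S)-acid is used with no other change.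

**Western half (C9–C14, C1, C15–C17)**

Step 1
Reactants: 1 3-[(tert-butyldimethylsilyl)oxy]propanal; 2 isopropenylmagnesium bromide
Product: 3 (±)-5-[(tert-butyldimethylsilyl)oxy]-2-methylpent-1-en-3-ol
Conditions: THF, −78 → 0 °C; aq NH4Cl
Reagents that add atoms: none
Why: Grignard 1,2-addition to an unhindered aldehyde should be clean, and the new carbinol centre may stay racemic because it is erased in step 2.

Step 2
Reactants: 3 (±)-5-[(tert-butyldimethylsilyl)oxy]-2-methylpent-1-en-3-ol; 4 triethyl orthoacetate
Product: 5 ethyl (4E)-7-[(tert-butyldimethylsilyl)oxy]-4-methylhept-4-enoate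
Conditions: 4 (6 equiv), EtCO2H (5 mol %), 140 °C, EtOH distilled off
Reagents that add atoms: none
Why: Johnson–Claisen rearrangement through a chair transition state with the CH2CH2OTBS group equatorial should convert the carbinol into the E-trisubstituted C11=C12 alkene while adding C14 and C1.

Step 3
Reactants: 5 ethyl (4E)-7-[(tert-butyldimethylsilyl)oxy]-4-methylhept-4-enoate
Product: 6 (4E)-7-[(tert-butyldimethylsilyl)oxy]-4-methylhept-4-enal
Conditions: i-Bu2AlH (1.05 equiv), CH2Cl2, −78 °C; aq Rochelle salt
Reagents that add atoms: none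
Why: Partial ester reduction stops at the aluminium hemiacetal at −78 °C and should release the C1 aldehyde on work-up without touching the silyl ether or the alkene.

Step 4
Reactants: 6 (4E)-7-[(tert-butyldimethylsilyl)oxy]-4-methylhept-4-enal; 7 methyl acrylate
Product: 8 (±)-methyl (6E)-9-[(tert-butyldimethylsilyl)oxy]-3-hydroxy-6-methyl-2-methylidenenon-6-enoate
Conditions: 7 (3 equiv), DABCO (1 equiv), neat, rt, several days
Reagents that add atoms: none
Why: The Morita–Baylis–Hillman reaction of an unbranched aliphatic aldehyde joins C1 to C15, and the racemic carbinol centre is erased in step 6.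

Step 5
Reactants: 8 (±)-methyl (6E)-9-[(tert-butyldimethylsilyl)oxy]-3-hydroxy-6-methyl-2-methylidenenon-6-enoate
Product: 9 (±)-methyl (6E)-3-acetoxy-9-[(tert-butyldimethylsilyl)oxy]-6-methyl-2-methylidenenon-6-enoate
Conditions: Ac2O, pyridine, DMAP (cat.), CH2Cl2, 0 °C
Reagents that add atoms: acetic anhydride, CC(=O)OC(C)=O
Why: Simple O-acylation turns the hydroxyl into the leaving group needed for the allylic transposition.

Step 6
Reactants: 9 (±)-methyl (6E)-3-acetoxy-9-[(tert-butyldimethylsilyl)oxy]-6-methyl-2-methylidenenon-6-enoate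
Product: 10 methyl (2E,6E)-9-[(tert-butyldimethylsilyl)oxy]-6-methyl-2-[(4,4,5,5-tetramethyl-1,3,2-dioxaborolan-2-yl)methyl]nona-2,6-dienoate (C14 chain cis to CH2B and trans to the ester)
Conditions: B2pin2 (1.1 equiv), CuCl (10 mol %), KOAc (1.1 equiv), DMF, rt
Reagents that add atoms: bis(pinacolato)diboron, CC1(C)OB(OC1(C)C)B1OC(C)(C)C(C)(C)O1
Why: Copper-catalysed Miyaura-type allylic borylation (conjugate borylation at C17, then β-acetoxy elimination, overall SN2′) should give the primary allylboronate, with elimination from the conformer that keeps the alkyl chain away from the ester setting the Z-crotyl-type geometry.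

**Eastern half (C2–C8, C19)**

Step 7
Reactants: 11 geranyl acetate
Product: 12 (±)-(2E)-5-(3,3-dimethyloxiran-2-yl)-3-methylpent-2-en-1-yl acetate
Conditions: mCPBA (1.0 equiv), CH2Cl2, 0 °C
Reagents that add atoms: mCPBA, OOC(=O)c1cccc(Cl)c1
Why: Prilezhaev epoxidation selects the electron-rich terminal alkene over the alkene deactivated by the allylic acetate, and the racemic epoxide is destroyed in step 8.

Step 8
Reactants: 12 (±)-(2E)-5-(3,3-dimethyloxiran-2-yl)-3-methylpent-2-en-1-yl acetate
Product: 13 (2E)-3-methyl-6-oxohex-2-en-1-yl acetate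
Conditions: H5IO6 (1.2 equiv), THF/Et2O, 0 °C
Reagents that add atoms: none
Why: Acid-promoted epoxide hydration followed by Malaprade glycol cleavage in the same flask should excise acetone and leave the C7 aldehyde with the E-alkene untouched.

Step 9
Reactants: 13 (2E)-3-methyl-6-oxohex-2-en-1-yl acetate; 14 dimethyl (1-diazo-2-oxopropyl)phosphonate
Product: 15 (2E)-3-methylhept-2-en-6-yn-1-ol
Conditions: 14 (1.3 equiv), K2CO3 (3 equiv), MeOH, 0 °C → rt
Reagents that add atoms: none
Why: Seyferth–Gilbert homologation in its Ohira–Bestmann form adds C8 as a terminal alkyne, and the K2CO3/MeOH medium methanolyses the allylic acetate at the same time, which is wanted here.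

Step 10
Reactants: 15 (2E)-3-methylhept-2-en-6-yn-1-ol
Product: 16 triethyl{[(2E)-3-methylhept-2-en-6-yn-1-yl]oxy}silane
Conditions: Et3SiCl, imidazole, CH2Cl2, 0 °C
Reagents that add atoms: chlorotriethylsilane, CC[Si](Cl)(CC)CC
Why: Silylation masks the C2 oxygen with a group that survives n-BuLi and can later be oxidised directly to the aldehyde.

Step 11
Reactants: 16 triethyl{[(2E)-3-methylhept-2-en-6-yn-1-yl]oxy}silane
Product: 19 (6E)-6-methyl-8-[(triethylsilyl)oxy]oct-6-en-2-yn-1-yl acetate, via lithium acetylide 17 (not isolated), via lithium alkoxide 18 (not isolated)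
Conditions: n-BuLi (1.05 equiv), THF, −78 °C; (CH2O)n (1.5 equiv), → rt; Ac2O (2 equiv), 0 °C
Reagents that add atoms: n-butyllithium, [Li]CCCC (lithium only in 17 and 18); formaldehyde (from paraformaldehyde), C=O; acetic anhydride, CC(=O)OC(C)=O
Why: Acetylide hydroxymethylation installs C19, and trapping the propargylic alkoxide with Ac2O places the acetate of the target on the only free oxygen, so C2–O and C19–O are differentiated from the start.

Step 12
Reactants: 19 (6E)-6-methyl-8-[(triethylsilyl)oxy]oct-6-en-2-yn-1-yl acetate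
Product: 21 (2E,6E)-2-iodo-6-methyl-8-[(triethylsilyl)oxy]octa-2,6-dien-1-yl acetate, via alkenylstannane 20 (not isolated)
Conditions: PdCl2(PPh3)2 (3 mol %), Bu3SnH (1.15 equiv, slow addition), THF, 0 °C; then I2 (1.2 equiv), CH2Cl2, 0 °C
Reagents that add atoms: tributyltin hydride, CCCC[SnH](CCCC)CCCC (tin only in 20); iodine, II
Why: Palladium-catalysed syn-hydrostannation should place tin on C8, the alkyne carbon next to the electron-withdrawing CH2OAc group, and stereoretentive iododestannylation then fixes C6 cis to C19 with iodine trans to C6.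

Step 13
Reactants: 21 (2E,6E)-2-iodo-6-methyl-8-[(triethylsilyl)oxy]octa-2,6-dien-1-yl acetate
Product: 22 (2E,6E)-2-iodo-6-methyl-8-oxoocta-2,6-dien-1-yl acetate
Conditions: (COCl)2 (4 equiv), DMSO (8 equiv), CH2Cl2, −78 → −40 °C; Et3N (15 equiv), → 0 °C
Reagents that add atoms: none
Why: Swern oxidation applied directly to a primary allylic triethylsilyl ether cleaves the labile Si–O bond with activated DMSO and collapses the alkoxysulfonium salt to the E-enal, while the acetate and the alkenyl iodide are inert.

**Union and end game**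

Step 14
Reactants: 10 methyl (2E,6E)-9-[(tert-butyldimethylsilyl)oxy]-6-methyl-2-[(4,4,5,5-tetramethyl-1,3,2-dioxaborolan-2-yl)methyl]nona-2,6-dienoate; 22 (2E,6E)-2-iodo-6-methyl-8-oxoocta-2,6-dien-1-yl acetate
Product: 24 (4S,5S)-5-[(1E,5E)-7-acetoxy-6-iodo-2-methylhepta-1,5-dien-1-yl]-4-{(3E)-6-[(tert-butyldimethylsilyl)oxy]-3-methylhex-3-en-1-yl}-3-methylidenedihydrofuran-2(3H)-one, via pinacol borate 23 (not isolated)
Conditions: 10 (1.3 equiv), (R)-TRIP [(R)-3,3′-bis(2,4,6-triisopropylphenyl)-1,1′-binaphthyl-2,2′-diyl hydrogen phosphate, 10 mol %], 4 Å MS, toluene, 0 °C → rt; then PPTS (20 mol %), 40 °C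
Reagents that add atoms: none
Why: Chiral-phosphoric-acid-catalysed allylboration through a closed chair transition state translates the boronate geometry (C14 cis to CH2B) into the C1/C2 syn relationship, the catalyst should expose the Re face of the enal to give 2S and hence 1S, and mild acid lactonisation of the borate expels MeOBpin to give the cis-fused α-methylene lactone.

Step 15
Reactants: 24 the silyl-protected lactone of step 14
Product: 25 (4S,5S)-5-[(1E,5E)-7-acetoxy-6-iodo-2-methylhepta-1,5-dien-1-yl]-4-[(3E)-6-hydroxy-3-methylhex-3-en-1-yl]-3-methylidenedihydrofuran-2(3H)-one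
Conditions: HF·pyridine, pyridine, THF, 0 °C → rt
Reagents that add atoms: none
Why: Buffered fluoride desilylation frees the C9 hydroxyl without hydrolysing the acetate, opening the lactone or adding to the acrylate.

Step 16
Reactants: 25 the C9 alcohol of step 15
Product: 26 (4S,5S)-5-[(1E,5E)-7-acetoxy-6-iodo-2-methylhepta-1,5-dien-1-yl]-4-[(3E)-6-iodo-3-methylhex-3-en-1-yl]-3-methylidenedihydrofuran-2(3H)-one
Conditions: PPh3 (1.3 equiv) and I2 (1.3 equiv) premixed, imidazole (1.5 equiv), CH2Cl2, 0 °C
Reagents that add atoms: iodine, II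
Why: Appel iodination of a primary alcohol proceeds under neutral conditions, and premixing phosphine and iodine leaves no free PPh3 to add to the α-methylene lactone.

Step 17
Reactants: 26 the seco-diiodide of step 16
Product: 28 (1S,2S,3E,7Z,11E)-19-acetoxycembra-3,7,11,15(17)-tetraen-16,2-olide (CNP0158848.2), via alkylzinc iodide 27 (not isolated)
Conditions: Zn dust (4 equiv, activated with BrCH2CH2Br and Me3SiCl), THF (0.5 M), 35 °C, 3 h; supernatant freed from excess Zn and added by syringe pump (12 h) to Pd2(dba)3 (5 mol %), DPEphos (11 mol %), THF (final 1 mM), 35 °C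
Reagents that add atoms: zinc, [Zn] (zinc only in 27)
Why: Zinc should insert only into the primary C9–I bond because the alkenyl C8–I bond, the esters and the acrylate are inert to zinc dust in THF; zerovalent palladium then adds oxidatively to C8–I much faster than it ionises the allylic acetate or the allylic C2–O bond, intramolecular transmetalation gives a 15-membered alkyl(alkenyl)palladacycle, and reductive elimination forges C8–C9. The closest known reaction type is the Negishi coupling of homoallylzinc reagents with alkenyl iodides that builds 1,5-dienes, run here intramolecularly under pseudo-high dilution. The one ring closed is the 14-membered carbocycle, formed end-to-end with the new bond in the ring and both flanking alkenes (C7=C8 and C11=C12) endocyclic with trans ring paths. No stereocentre is created: C1 and C2 each lie six bonds from the reacting carbons and are untouched, and the C7=C8 geometry is carried over by stereoretentive oxidative addition and reductive elimination, so C9 takes the place of iodine trans to C6. The step needs intramolecular over intermolecular coupling, which slow addition to 1 mM and the chain pre-bent by three trisubstituted alkenes and the cis-lactone should secure, and reductive elimination over β-hydride elimination, which the wide-bite-angle diphosphine should secure. Carbopalladation of C15=C17 is disfavoured because it would need a strained transannular ten-membered closure, whereas transmetalation from zinc is fast near room temperature.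

**Compound list**

1 | 3-[(tert-butyldimethylsilyl)oxy]propanal | O=CCCO[Si](C)(C)C(C)(C)C | starting material
2 | isopropenylmagnesium bromide | C=C(C)[Mg]Br | starting material
3 | (±)-5-[(tert-butyldimethylsilyl)oxy]-2-methylpent-1-en-3-ol | C=C(C)C(O)CCO[Si](C)(C)C(C)(C)C | intermediate
4 | triethyl orthoacetate | CC(OCC)(OCC)OCC | starting material
5 | ethyl (4E)-7-[(tert-butyldimethylsilyl)oxy]-4-methylhept-4-enoate | CCOC(=O)CC/C(C)=C/CCO[Si](C)(C)C(C)(C)C | intermediate
6 | (4E)-7-[(tert-butyldimethylsilyl)oxy]-4-methylhept-4-enal | O=CCC/C(C)=C/CCO[Si](C)(C)C(C)(C)C | intermediate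
7 | methyl acrylate | C=CC(=O)OC | starting material
8 | (±)-methyl (6E)-9-[(tert-butyldimethylsilyl)oxy]-3-hydroxy-6-methyl-2-methylidenenon-6-enoate | C=C(C(=O)OC)C(O)CC/C(C)=C/CCO[Si](C)(C)C(C)(C)C | intermediate
9 | (±)-methyl (6E)-3-acetoxy-9-[(tert-butyldimethylsilyl)oxy]-6-methyl-2-methylidenenon-6-enoate | C=C(C(=O)OC)C(OC(C)=O)CC/C(C)=C/CCO[Si](C)(C)C(C)(C)C | intermediate
10 | methyl (2E,6E)-9-[(tert-butyldimethylsilyl)oxy]-6-methyl-2-[(pinacolboryl)methyl]nona-2,6-dienoate | COC(=O)/C(CB1OC(C)(C)C(C)(C)O1)=C/CC/C(C)=C/CCO[Si](C)(C)C(C)(C)C | intermediate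
11 | geranyl acetate | CC(C)=CCC/C(C)=C/COC(C)=O | starting material
12 | (±)-(2E)-5-(3,3-dimethyloxiran-2-yl)-3-methylpent-2-en-1-yl acetate | CC1(C)OC1CC/C(C)=C/COC(C)=O | intermediate
13 | (2E)-3-methyl-6-oxohex-2-en-1-yl acetate | O=CCC/C(C)=C/COC(C)=O | intermediate
14 | dimethyl (1-diazo-2-oxopropyl)phosphonate | CC(=O)C(=[N+]=[N-])P(=O)(OC)OC | starting material
15 | (2E)-3-methylhept-2-en-6-yn-1-ol | C#CCC/C(C)=C/CO | intermediate
16 | triethyl{[(2E)-3-methylhept-2-en-6-yn-1-yl]oxy}silane | C#CCC/C(C)=C/CO[Si](CC)(CC)CC | intermediate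
17 | lithium acetylide of 16 | [Li]C#CCC/C(C)=C/CO[Si](CC)(CC)CC | intermediate
18 | lithium (6E)-6-methyl-8-[(triethylsilyl)oxy]oct-6-en-2-yn-1-olate | [Li]OCC#CCC/C(C)=C/CO[Si](CC)(CC)CC | intermediate
19 | (6E)-6-methyl-8-[(triethylsilyl)oxy]oct-6-en-2-yn-1-yl acetate | CC(=O)OCC#CCC/C(C)=C/CO[Si](CC)(CC)CC | intermediate
20 | (2E,6E)-6-methyl-2-(tributylstannyl)-8-[(triethylsilyl)oxy]octa-2,6-dien-1-yl acetate | CC(=O)OC/C([Sn](CCCC)(CCCC)CCCC)=C\CC/C(C)=C/CO[Si](CC)(CC)CC | intermediate
21 | (2E,6E)-2-iodo-6-methyl-8-[(triethylsilyl)oxy]octa-2,6-dien-1-yl acetate | CC(=O)OC/C(I)=C\CC/C(C)=C/CO[Si](CC)(CC)CC | intermediate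
22 | (2E,6E)-2-iodo-6-methyl-8-oxoocta-2,6-dien-1-yl acetate | CC(=O)OC/C(I)=C\CC/C(C)=C/C=O | intermediate
23 | methyl (3S,6E)-3-[(1S,2E,6E)-8-acetoxy-7-iodo-3-methyl-1-(pinacolboryloxy)octa-2,6-dien-1-yl]-9-[(tert-butyldimethylsilyl)oxy]-6-methyl-2-methylidenenon-6-enoate | COC(=O)C(=C)[C@H](CC/C(C)=C/CCO[Si](C)(C)C(C)(C)C)[C@@H](OB1OC(C)(C)C(C)(C)O1)/C=C(\C)CC/C=C(\COC(C)=O)I | intermediate
24 | (4S,5S)-cis-lactone with C9–OTBS and C8–I | C=C1C(=O)O[C@@H](/C=C(\C)CC/C=C(\COC(C)=O)I)[C@H]1CC/C(C)=C/CCO[Si](C)(C)C(C)(C)C | intermediate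
25 | (4S,5S)-cis-lactone with C9–OH and C8–I | C=C1C(=O)O[C@@H](/C=C(\C)CC/C=C(\COC(C)=O)I)[C@H]1CC/C(C)=C/CCO | intermediate
26 | (4S,5S)-cis-lactone with C9–I and C8–I (seco-diiodide) | C=C1C(=O)O[C@@H](/C=C(\C)CC/C=C(\COC(C)=O)I)[C@H]1CC/C(C)=C/CCI | intermediate
27 | C9 alkylzinc iodide of 26 | C=C1C(=O)O[C@@H](/C=C(\C)CC/C=C(\COC(C)=O)I)[C@H]1CC/C(C)=C/CC[Zn]I | intermediate
28 | (1S,2S,3E,7Z,11E)-19-acetoxycembra-3,7,11,15(17)-tetraen-16,2-olide (CNP0158848.2) | C=C1C(=O)O[C@H]2/C=C(\C)CC/C=C(\COC(C)=O)CC/C=C(\C)CC[C@@H]12 | target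

**Step count and risks**

Total step count: 17 (six for the western half, seven for the eastern half, four after union).
Longest linear sequence: 11 steps (steps 7–17, from geranyl acetate).

The three steps most likely to fail are these.

Step 17 (macrocyclic Negishi coupling).
- What may go wrong: macrocyclic transmetalation is slow, so intermolecular transmetalation (oligomerisation) may compete. The C9–Zn bond may be protonated by adventitious water in the large solvent volume. The long-lived alkenylpalladium may be intercepted by the C15=C17 acrylate.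
- The fallback sets out from 25 and comes back at 28. It removes the acrylate before the same bond is closed.
- Conjugate addition of thiophenol (PhSH, cat. Et3N, CH2Cl2) to 25 should give the α-(phenylsulfanylmethyl) lactone alcohol F1, whose C15 epimers are inconsequential.
- Appel iodination gives the masked diiodide F2, and zinc insertion gives the masked alkylzinc iodide F3.
- With no Michael acceptor or Heck acceptor left, F3 can be cyclised at C8–C9 at higher temperature and catalyst loading to the macrocyclic sulfide F4.
- NaIO4 oxidation gives the macrocyclic sulfoxide F5, and thermolysis (toluene, 110 °C, CaCO3) restores C15=C17 by syn-elimination to give 28.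

Step 14 (catalytic asymmetric allylboration/lactonisation).
- What may go wrong: the ester-deactivated allylboronate may add sluggishly, so that uncatalysed background addition and poor facial discrimination erode enantiopurity. The doubly allylic C2–O bond may ionise during acid-promoted lactonisation and leak to the trans-lactone.
- The fallback sets out from 8 and comes back at 24. It replaces boron and Brønsted acid by a catalytic asymmetric allylation of the Nozaki–Hiyama–Kishi type.
- NBS/Me2S (CH2Cl2, 0 °C) converts 8 with allylic transposition into the (Z)-allylic bromide F6.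
- F6 is coupled with enal 22 using CrCl2 (10 mol %), a chiral carbazole-bis(oxazoline) ligand, Mn powder and Cp2ZrCl2 in THF at rt. No nickel salt is added, so the alkenyl iodide should stay inert.
- The closed transition state of the ester-anti allylchromium species should again give the syn adduct, which lactonises on mild acidic work-up to 24.

Step 12 (hydrostannation/iodination).
- What may go wrong: tin may be delivered partly to C7, and zerovalent palladium may ionise the propargylic acetate, with hydride reduction to an allene.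
- The fallback sets out from 16 and comes back at 21. It polarises the alkyne strongly before the tin hydride is added.
- n-BuLi then ClCO2Me gives the ynoate F7.
- Pd(PPh3)4/Bu3SnH gives, by syn-addition with tin α to the ester, the α-stannyl enoate F8.
- I2 gives the (E)-α-iodo enoate F9, and i-Bu2AlH (2.2 equiv, −78 °C) gives the iodo allylic alcohol F10.
- Ac2O/pyridine then gives 21.

**Further compounds**

F1 | step 17 | thiophenol adduct of 25 (C1 and C2 as in 25, C15 epimers) | O=C1O[C@@H](/C=C(\C)CC/C=C(\COC(C)=O)I)[C@@H](CC/C(C)=C/CCO)C1CSc1ccccc1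
F2 | step 17 | masked diiodide (C9–I analogue of F1) | O=C1O[C@@H](/C=C(\C)CC/C=C(\COC(C)=O)I)[C@@H](CC/C(C)=C/CCI)C1CSc1ccccc1
F3 | step 17 | masked C9 alkylzinc iodide | O=C1O[C@@H](/C=C(\C)CC/C=C(\COC(C)=O)I)[C@@H](CC/C(C)=C/CC[Zn]I)C1CSc1ccccc1
F4 | step 17 | macrocyclic sulfide (17-phenylsulfanyl-15,17-dihydro derivative of 28) | O=C1O[C@H]2/C=C(\C)CC/C=C(\COC(C)=O)CC/C=C(\C)CC[C@H]2C1CSc1ccccc1
F5 | step 17 | macrocyclic sulfoxide of F4 | O=C1O[C@H]2/C=C(\C)CC/C=C(\COC(C)=O)CC/C=C(\C)CC[C@H]2C1CS(=O)c1ccccc1
F6 | step 14 | methyl (2Z,6E)-2-(bromomethyl)-9-[(tert-butyldimethylsilyl)oxy]-6-methylnona-2,6-dienoate | COC(=O)/C(CBr)=C/CC/C(C)=C/CCO[Si](C)(C)C(C)(C)C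
F7 | step 12 | methyl (6E)-6-methyl-8-[(triethylsilyl)oxy]oct-6-en-2-ynoate | COC(=O)C#CCC/C(C)=C/CO[Si](CC)(CC)CC
F8 | step 12 | methyl (2E,6E)-6-methyl-2-(tributylstannyl)-8-[(triethylsilyl)oxy]octa-2,6-dienoate | COC(=O)/C([Sn](CCCC)(CCCC)CCCC)=C\CC/C(C)=C/CO[Si](CC)(CC)CC
F9 | step 12 | methyl (2E,6E)-2-iodo-6-methyl-8-[(triethylsilyl)oxy]octa-2,6-dienoate | COC(=O)/C(I)=C\CC/C(C)=C/CO[Si](CC)(CC)CC
F10 | step 12 | (2E,6E)-2-iodo-6-methyl-8-[(triethylsilyl)oxy]octa-2,6-dien-1-ol | OC/C(I)=C\CC/C(C)=C/CO[Si](CC)(CC)CC
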